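The quinone ring B (C1, C2, C3, C4, C4a, C8a) is cut at C1–C8a and C4–C4a into phenyllithium and a squarate-derived cyclobutenedione. Its four carbons already carry the oxygen, oxygen, carbon, oxygen pattern of C1–C4. The key step heats a 4-hydroxy-4-phenylcyclobutenone. Strain-driven 4π opening to a dienylketene, 6π closure onto the phenyl ring and oxidation deliver the naphthoquinone in one operation. It exploits the unsubstituted benzo ring A, which makes both ortho carbons and both squarate carbonyls equivalent. It also exploits the side-chain oxygen, five bonds from C2, which serves as a temporary dihydropyran ether on C2. The dienol arm arrives by cross-metathesis.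

Key step: step 3

Assumption: the [C@@H] centre is read as (R) and the enoate double bond as (E); compounds 1, 2, 7, 13, 16 and 17 are taken as purchasable.

Step 1
Reactants: 1 3,3-dimethyloxetane; 2 dimethyl squarate (3,4-dimethoxycyclobut-3-ene-1,2-dione)
Product: 6 pyran-fused cyclobutenedione 4,4-dimethyl-2-oxabicyclo[4.2.0]oct-1(6)-ene-7,8-dione, via lithio alkoxide dianion 3 (not isolated), via squarate adduct diol 4 (not isolated), via methoxy dione alcohol 5 (not isolated)
Conditions: lithium 4,4'-di-tert-butylbiphenylide (LiDBB, 2.0 equiv), THF, 0 °C; cannulate into 2, THF, −78 °C; then 6 M aq HCl, −78 °C → rt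
Reagents that add atoms: water, O
Why: Reductive lithiation of the strained oxetane gives the γ-lithioalkoxide 3, whose carbanion adds 1,2 to a squarate carbonyl, after which aqueous acid performs the usual allylic hydrolysis of 4 to cyclobutenedione 5 and the freed primary alcohol replaces the remaining vinylogous methyl ester by a 6-endo-trig addition–elimination assisted by the gem-dimethyl group.

Step 2
Reactants: 6 pyran-fused cyclobutenedione; 7 phenyllithium
Product: 8 racemic 8-hydroxy-4,4-dimethyl-8-phenyl-2-oxabicyclo[4.2.0]oct-1(6)-en-7-one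
Conditions: 7 (1.1 equiv), THF, −78 °C; sat. aq NH4Cl
Reagents that add atoms: none
Why: 1,2-Addition of an organolithium to a cyclobutenedione should occur at C8, the carbonyl outside the vinylogous ester, to give racemic 8, whose stereocentre disappears in step 3, and attack at C7 would be harmless because it leads to the same hydroquinone.

Step 3
Reactants: 8 racemic 4-hydroxy-4-phenylcyclobutenone
Product: 11 3,3-dimethyl-3,4-dihydro-2H-benzo[g]chromene-5,10-dione, via dienylketene 9 (not isolated), via hydroquinone 10 (not isolated)
Conditions: degassed p-xylene (dilute), 138 °C; then Ag2O, rt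
Reagents that add atoms: none
Why: Heating opens the strained cyclobutenone by conrotatory 4π electrocyclic cleavage of C7–C8, the donor hydroxyl rotating outward so that the phenyl group turns inward next to the ketene in (Z)-dienylketene 9. Ring B then closes by a thermally allowed disrotatory 6π electrocyclisation that joins the ketene carbon to an ortho carbon of the phenyl ring (the C4–C4a bond of the target), and tautomerisation restores aromaticity as hydroquinone 10, which Ag2O dehydrogenates to quinone 11. The closest known reaction type is the Moore rearrangement, the thermal ring expansion of 4-aryl-4-hydroxycyclobutenones to 1,4-hydroquinones. No stereocentre is formed and the racemic carbinol centre of 8 is erased. The step needs torquoselectivity, secured by the hydroxyl donor, and an s-cis dienylketene, secured by the dihydropyran ring that ties C6 to C1, while the two ortho carbons of the unsubstituted phenyl ring are equivalent so no regiochemical question arises. Release of cyclobutene strain together with aromatisation should make the cascade irreversible.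

Step 4
Reactants: 11 pyranonaphthoquinone
Product: 12 2-hydroxy-3-(3-hydroxy-2,2-dimethylpropyl)naphthalene-1,4-dione
Conditions: 1 M aq NaOH, THF, 50 °C, Ar; then 1 M HCl, 0 °C, to pH 3
Reagents that add atoms: sodium hydroxide, [Na+].[OH-]
Why: Addition–elimination of hydroxide at C2 of the 2-alkoxy-1,4-naphthoquinone (vinylogous ester saponification) expels the tethered primary alkoxide and is made irreversible by formation of the delocalised hydroxyquinone anion, so the temporary dihydropyran is removed and both oxygens of the target appear.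

Step 5
Reactants: 12 hydroxyquinone alcohol; 13 methacrylic anhydride
Product: 15 3-(3-hydroxy-1,4-dioxo-1,4-dihydronaphthalen-2-yl)-2,2-dimethylpropyl methacrylate, via bis-methacrylate 14 (not isolated)
Conditions: 13 (2.5 equiv), Et3N, DMAP (cat.), BHT (trace), CH2Cl2, 0 °C → rt; then MeOH, rt
Reagents that add atoms: none
Why: DMAP-catalysed acylation esterifies both hydroxyls, and the quinonyl ester of 14, a vinylogous mixed anhydride, should be cleaved by methanol under the same catalysis far faster than the hindered neopentyl-type methacrylate, leaving 15.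

Step 6
Reactants: 16 (R)-but-3-yn-2-ol; 17 but-3-enylmagnesium bromide
Product: 18 (2R)-3-methylidenehept-6-en-2-ol
Conditions: 17 (2.5 equiv), CuI (15 mol %), THF/Et2O, −10 °C → rt; sat. aq NH4Cl
Reagents that add atoms: none
Why: In this copper-catalysed carbomagnesiation of a propargylic alkoxide the magnesium alkoxide directs the butenyl group to the internal alkyne carbon through a five-membered oxamagnesacycle, protonolysis gives the 1,1-disubstituted alkene, and the (R) carbinol centre bought with 16 is not touched.

Step 7
Reactants: 15 naphthoquinone methacrylate; 18 (R)-dienol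
Product: 19 rhinacanthin I
Conditions: second-generation Hoveyda–Grubbs catalyst (5 mol %), 18 (3 equiv), CH2Cl2, 40 °C, Ar sparge
Reagents that add atoms: none
Why: Olefin cross-metathesis of the monosubstituted alkene of 18 with the methacrylate should give the thermodynamically preferred (E)-trisubstituted enoate, since the hindered 1,1-disubstituted allylic-alcohol alkene does not engage, ring closure within 18 would require a cyclobutene, and the quinone itself suppresses hydride-mediated double-bond migration, while the (R) centre is untouched.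

Compound list
1 | 3,3-dimethyloxetane | CC1(C)COC1 | starting material
2 | dimethyl squarate (3,4-dimethoxycyclobut-3-ene-1,2-dione) | COC1=C(OC)C(=O)C1=O | starting material
3 | lithium 3-lithio-2,2-dimethylpropan-1-olate | [Li]CC(C)(C)CO[Li] | intermediate
4 | racemic 4-hydroxy-4-(3-hydroxy-2,2-dimethylpropyl)-2,3-dimethoxycyclobut-2-en-1-one | COC1=C(OC)C(O)(CC(C)(C)CO)C1=O | intermediate
5 | 3-(3-hydroxy-2,2-dimethylpropyl)-4-methoxycyclobut-3-ene-1,2-dione | COC1=C(CC(C)(C)CO)C(=O)C1=O | intermediate
6 | 4,4-dimethyl-2-oxabicyclo[4.2.0]oct-1(6)-ene-7,8-dione | O=C1C(=O)C2=C1CC(C)(C)CO2 | intermediate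
7 | phenyllithium | [Li]c1ccccc1 | starting material
8 | racemic 8-hydroxy-4,4-dimethyl-8-phenyl-2-oxabicyclo[4.2.0]oct-1(6)-en-7-one | O=C1C2=C(OCC(C)(C)C2)C1(O)c1ccccc1 | intermediate
9 | [(2Z)-2-[hydroxy(phenyl)methylidene]-5,5-dimethyloxan-3-ylidene]methanone (dienylketene) | O=C=C1CC(C)(C)CO/C1=C(\O)c1ccccc1 | intermediate
10 | 3,3-dimethyl-3,4-dihydro-2H-benzo[g]chromene-5,10-diol | CC1(C)COc2c(O)c3ccccc3c(O)c2C1 | intermediate
11 | 3,3-dimethyl-3,4-dihydro-2H-benzo[g]chromene-5,10-dione | CC1(C)COC2=C(C1)C(=O)c1ccccc1C2=O | intermediate
12 | 2-hydroxy-3-(3-hydroxy-2,2-dimethylpropyl)naphthalene-1,4-dione | CC(C)(CO)CC1=C(O)C(=O)c2ccccc2C1=O | intermediate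
13 | methacrylic anhydride | C=C(C)C(=O)OC(=O)C(C)=C | starting material
14 | 3-[3-(methacryloyloxy)-1,4-dioxo-1,4-dihydronaphthalen-2-yl]-2,2-dimethylpropyl methacrylate | C=C(C)C(=O)OCC(C)(C)CC1=C(OC(=O)C(C)=C)C(=O)c2ccccc2C1=O | intermediate
15 | 3-(3-hydroxy-1,4-dioxo-1,4-dihydronaphthalen-2-yl)-2,2-dimethylpropyl methacrylate | C=C(C)C(=O)OCC(C)(C)CC1=C(O)C(=O)c2ccccc2C1=O | intermediate
16 | (R)-but-3-yn-2-ol | C#C[C@@H](C)O | starting material
17 | but-3-enylmagnesium bromide | C=CCC[Mg]Br | starting material
18 | (2R)-3-methylidenehept-6-en-2-ol | C=CCCC(=C)[C@@H](C)O | intermediate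
19 | rhinacanthin I, 3-(3-hydroxy-1,4-dioxo-1,4-dihydronaphthalen-2-yl)-2,2-dimethylpropyl (2E,7R)-7-hydroxy-2-methyl-6-methylideneoct-2-enoate | C=C(CC/C=C(\C)C(=O)OCC(C)(C)CC1=C(O)C(=O)c2ccccc2C1=O)[C@@H](C)O | target

Total step count: 7. Longest linear sequence: 6 (steps 1, 2, 3, 4, 5, 7).

Steps most likely to fail

Step 1. The reductive cleavage may stay incomplete. The alkoxide-bearing organolithium may aggregate and add sluggishly. The alkoxide end may attack the squarate ester, and ether exchange may run between molecules instead of closing the ring. The fallback sets out from 2 and comes back at 6, using a protected monoanion and separate stages. Purchased 3-bromo-2,2-dimethylpropan-1-ol is silylated (TBSCl, imidazole) to (3-bromo-2,2-dimethylpropoxy)(tert-butyl)dimethylsilane F1. Magnesium in THF converts it to the Grignard reagent F2, which adds to 2 at −78 °C to give the silylated squarate adduct F3. Brief cold dilute HCl turns this into the silylated methoxy dione F4, which is purified. TsOH·H2O in wet MeCN removes the silyl group to give 5, which closes to 6 when methanol is driven off azeotropically from toluene.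

Step 3. The hydroxyl may rotate inward, or the ketene may be captured by the hydroxyl, which would divert material toward butenolide formation. The strained bicycle may also decompose at the temperature needed for ring opening. The fallback sets out from 7 and comes back at 12, closing ring B by a Dötz benzannulation instead.
- Compound 7 adds to Cr(CO)6 to give lithium benzoylpentacarbonylchromate F5, and Me3OBF4 methylates it to pentacarbonyl[methoxy(phenyl)carbene]chromium F6.
- Heating F6 with purchased 2,2-dimethylpent-4-yn-1-ol in THF gives the Cr(CO)3-bound 2-(3-hydroxy-2,2-dimethylpropyl)-4-methoxynaphthalen-1-ol F7.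
- (NH4)2Ce(NO3)6 in aqueous MeCN oxidises it to 2-(3-hydroxy-2,2-dimethylpropyl)naphthalene-1,4-dione F8.
- H2O2/Na2CO3 gives the racemic quinone epoxide F9, and aqueous NaOH followed by cold acid isomerises it to 12.

Step 7. The 1,1-disubstituted methacrylate may turn over slowly, and the chelating hydroxyquinone may tie up the ruthenium. The dienol may be consumed by homodimerisation, and double-bond migration or loss of (E) selectivity may occur. The fallback sets out from 12 and 16 and comes back at 19, forming the enoate by carbonyl olefination.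
- Compound 12 is esterified with purchased 2-(diethoxyphosphoryl)propanoic acid (DCC, DMAP) to the naphthoquinone phosphonopropanoate F10.
- Compound 16 is carbomagnesiated with purchased [2-(1,3-dioxan-2-yl)ethyl]magnesium bromide and CuI to (2R)-5-(1,3-dioxan-2-yl)-3-methylidenepentan-2-ol F11.
- Aqueous acetic acid frees (5R)-5-hydroxy-4-methylidenehexanal F12, which is in equilibrium with its lactol.
- LiCl/DBU in MeCN joins F10 and F12 in an (E)-selective Horner–Wadsworth–Emmons olefination to 19.

Further compounds
F1 | step 1 | (3-bromo-2,2-dimethylpropoxy)(tert-butyl)dimethylsilane | CC(C)(CBr)CO[Si](C)(C)C(C)(C)C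
F2 | step 1 | [3-(tert-butyldimethylsilyloxy)-2,2-dimethylpropyl]magnesium bromide | CC(C)(C[Mg]Br)CO[Si](C)(C)C(C)(C)C
F3 | step 1 | racemic 4-[3-(tert-butyldimethylsilyloxy)-2,2-dimethylpropyl]-4-hydroxy-2,3-dimethoxycyclobut-2-en-1-one | COC1=C(OC)C(O)(CC(C)(C)CO[Si](C)(C)C(C)(C)C)C1=O
F4 | step 1 | 3-[3-(tert-butyldimethylsilyloxy)-2,2-dimethylpropyl]-4-methoxycyclobut-3-ene-1,2-dione | COC1=C(CC(C)(C)CO[Si](C)(C)C(C)(C)C)C(=O)C1=O
F5 | step 3 | lithium benzoylpentacarbonylchromate | [Li+].[O-]C(=[Cr])c1ccccc1.[C-]#[O+].[C-]#[O+].[C-]#[O+].[C-]#[O+].[C-]#[O+]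
F6 | step 3 | pentacarbonyl[methoxy(phenyl)carbene]chromium | COC(=[Cr])c1ccccc1.[C-]#[O+].[C-]#[O+].[C-]#[O+].[C-]#[O+].[C-]#[O+]
F7 | step 3 | tricarbonylchromium complex of 2-(3-hydroxy-2,2-dimethylpropyl)-4-methoxynaphthalen-1-ol | COc1cc(CC(C)(C)CO)c(O)c2ccccc12.[Cr].[C-]#[O+].[C-]#[O+].[C-]#[O+]
F8 | step 3 | 2-(3-hydroxy-2,2-dimethylpropyl)naphthalene-1,4-dione | CC(C)(CO)CC1=CC(=O)c2ccccc2C1=O
F9 | step 3 | racemic 1a-(3-hydroxy-2,2-dimethylpropyl)-1a,7a-dihydronaphtho[2,3-b]oxirene-2,7-dione | CC(C)(CO)CC12OC1C(=O)c1ccccc1C2=O
F10 | step 7 | 3-(3-hydroxy-1,4-dioxo-1,4-dihydronaphthalen-2-yl)-2,2-dimethylpropyl 2-(diethoxyphosphoryl)propanoate (racemic at the phosphonate carbon) | CCOP(=O)(OCC)C(C)C(=O)OCC(C)(C)CC1=C(O)C(=O)c2ccccc2C1=O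
F11 | step 7 | (2R)-5-(1,3-dioxan-2-yl)-3-methylidenepentan-2-ol | C=C(CCC1OCCCO1)[C@@H](C)O
F12 | step 7 | (5R)-5-hydroxy-4-methylidenehexanal | C=C(CCC=O)[C@@H](C)O
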